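**Plan**

- Target numbering: C1 is the monoprenyl carbon, C3 the acyl carbon, C5 the gem-diprenyl carbon, and C2, C4, C6 are the oxygenated carbons between them. Lupulone has one carbocycle and no stereocentre, so no stereochemistry has to be set.
- Retrosynthetic cuts, in order: the O–H bonds at O2 and O4 (masked as methoxymethyl enol ethers); the C3–C(=O) and C(=O)–CH2 bonds of the exocyclic ketone; the three ring–CH2 bonds to the prenyl groups at C1 and C5, one at a time; the C6–O bond of an aromatic precursor.
- Forward: the six-membered ring is bought as 2-iodoresorcinol and no ring is ever closed. The sequence is MOM protection, C–H borylation/oxidation (C6 oxygen), three successive ortho C-prenylations of which the last dearomatises the ring (C1, C5), carbonylative coupling at C3, and acetal hydrolysis.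
- Enabling feature: C3 is the sp2 ring carbon flanked by the oxygen-bearing carbons C2 and C4, and the carbonyl carbon of its exocyclic ketone can be supplied by CO between C3 and an isobutyl group. C3 carries iodine from the first compound on, which also blocks the para position during the prenylations.

Key step: step 7

Assumption: in the last step the acetal at O4 (next to the gem-diprenyl carbon) is taken to hydrolyse first; the opposite order passes through the isomeric monoacetal and gives the same product.

**Step 1**
Reactants: 1 2-iodoresorcinol (2-iodobenzene-1,3-diol)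
Product: 2 2-iodo-1,3-bis(methoxymethoxy)benzene
Conditions: MOMCl (2.5 equiv), i-Pr2NEt (3 equiv), CH2Cl2, 0 °C to rt
Reagents that add atoms: chloromethyl methyl ether, COCCl (two equivalents are incorporated)
Why: The two equivalent phenols are exhaustively O-alkylated by the reactive α-chloro ether under amine base (Williamson-type ether synthesis), so no selectivity issue arises and the iodine between the two new ethers already marks the future C3.

**Step 2**
Reactants: 2 2-iodo-1,3-bis(methoxymethoxy)benzene
Product: 4 4-iodo-3,5-bis(methoxymethoxy)phenol, via aryl pinacolboronate 3 (not isolated)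
Conditions: B2pin2 (1.0 equiv), [Ir(OMe)(cod)]2 (1.5 mol %), 4,4'-di-tert-butyl-2,2'-bipyridine (3 mol %), THF, 25–50 °C; then 30% aq. H2O2, aq. NaOH, 0 °C; aq. NH4Cl work-up
Reagents that add atoms: hydrogen peroxide, OO (phenol oxygen); bis(pinacolato)diboron, CC1(C)OB(OC1(C)C)B1OC(C)(C)C(C)(C)O1 (boron of 3 only)
Why: Iridium-catalysed C–H borylation is sterically controlled and should take the only ring hydrogen without an ortho substituent (C5 of the 1,2,3-trisubstituted arene), with aryl iodides and acetals tolerated, and alkaline peroxide then converts the C–B bond into C–O (one-pot borylation–oxidation phenol synthesis).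

**Step 3**
Reactants: 4 4-iodo-3,5-bis(methoxymethoxy)phenol; 5 prenyl bromide (1-bromo-3-methylbut-2-ene)
Product: 6 4-iodo-3,5-bis(methoxymethoxy)-2-(3-methylbut-2-enyl)phenol
Conditions: NaH (1.0 equiv), toluene, 0 °C; then 5 (1.0 equiv) added slowly, 0 °C to rt, dark
Reagents that add atoms: none
Why: In the non-polar medium the sodium phenoxide of 4 should react as a contact ion pair whose Na+, held by the phenoxide and the neighbouring acetal oxygen, delivers the allylic bromide to an ortho carbon (phenoxide ortho C-alkylation) while iodine blocks the para carbon, the dienone first formed tautomerises to phenol 6, and the one-to-one stoichiometry limits a second alkylation, whose product 7 is in any case the next intermediate and can be carried forward.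

**Step 4**
Reactants: 6 4-iodo-3,5-bis(methoxymethoxy)-2-(3-methylbut-2-enyl)phenol; 5 prenyl bromide
Product: 7 4-iodo-3,5-bis(methoxymethoxy)-2,6-bis(3-methylbut-2-enyl)phenol
Conditions: NaH (1.05 equiv), toluene, 0 °C; then 5 (1.1 equiv), 0 °C to rt, dark
Reagents that add atoms: none
Why: The same sodium-templated ortho C-alkylation of the phenoxide should take the one remaining unsubstituted ortho carbon, the only ring C–H left, and rearomatisation by tautomerisation gives the symmetric 2,6-diprenylphenol.

**Step 5**
Reactants: 7 4-iodo-3,5-bis(methoxymethoxy)-2,6-bis(3-methylbut-2-enyl)phenol; 5 prenyl bromide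
Product: 8 4-iodo-3,5-bis(methoxymethoxy)-2,6,6-tris(3-methylbut-2-enyl)cyclohexa-2,4-dien-1-one
Conditions: NaH (1.1 equiv), toluene, 0 °C; then 5 (1.3 equiv), rt (not above 25 °C), dark
Reagents that add atoms: none
Why: Both ortho carbons of the phenoxide of 7 are substituted and the para carbon carries iodine, so C-alkylation in the non-polar medium should quaternise one prenylated ortho carbon and stop at the blocked cyclohexa-2,4-dienone (dearomatising phenoxide ortho C-alkylation, as in the prenylation of deoxyhumulone-type acylphloroglucinols to hop β-acids), which has no acidic hydrogen and cannot be alkylated further.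

**Step 6**
Reactants: 9 2-methylpropene; 10 9-borabicyclo[3.3.1]nonane (9-BBN, commercial dimer or THF solution)
Product: 11 B-isobutyl-9-borabicyclo[3.3.1]nonane
Conditions: THF, 0 °C to rt, sealed vessel; solution used directly (1.5–2 equiv in step 7)
Reagents that add atoms: none
Why: Hydroboration of the 1,1-disubstituted alkene by 9-BBN places boron on the terminal CH2 (anti-Markovnikov addition), giving the B-primary-alkyl borane needed for selective alkyl transfer.

**Step 7**
Reactants: 8 4-iodo-3,5-bis(methoxymethoxy)-2,6,6-tris(3-methylbut-2-enyl)cyclohexa-2,4-dien-1-one; 11 B-isobutyl-9-borabicyclo[3.3.1]nonane; 12 carbon monoxide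
Product: 13 3,5-bis(methoxymethoxy)-4-(3-methylbutanoyl)-2,6,6-tris(3-methylbut-2-enyl)cyclohexa-2,4-dien-1-one (lupulone bis-MOM ether)
Conditions: PdCl2(dppf) (5 mol %), K3PO4 (3 equiv), CO (3 bar), THF–dioxane, 50 °C
Reagents that add atoms: none
Why: Zerovalent palladium, formed in situ from PdCl2(dppf), inserts into the C3–I bond of 8, CO undergoes migratory insertion to an acylpalladium iodide (divalent palladium), the phosphate-activated borane 11 transfers its primary isobutyl group in preference to the secondary bicyclic B–C bonds, and reductive elimination releases ketone 13, so the C3–C(=O) and C(=O)–CH2 bonds form in one catalytic cycle. The closest known reaction type is the carbonylative Suzuki–Miyaura coupling of alkenyl and aryl iodides with B-alkyl-9-BBN reagents under CO to give alkyl alkenyl ketones. No ring is closed and no stereocentre is created. The step needs CO insertion to precede transmetalation (otherwise direct C3–isobutyl coupling) and reductive elimination to precede β-hydride elimination of the isobutyl group; the two flanking methoxymethoxy-bearing carbons C2 and C4 crowd the C3–Pd bond so that transmetalation at the alkenylpalladium stage is slow while uptake of the small CO ligand is not, and the wide bite angle of dppf speeds acyl–alkyl reductive elimination. The medium is basic and free of Lewis or Brønsted acid, so the acetal enol ethers should persist, O-acylation cannot occur, and the trisubstituted prenyl alkenes, poor partners for acylpalladation, should remain untouched.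

**Step 8**
Reactants: 13 3,5-bis(methoxymethoxy)-4-(3-methylbutanoyl)-2,6,6-tris(3-methylbut-2-enyl)cyclohexa-2,4-dien-1-one
Product: 15 lupulone, via mono-MOM enol ether 14 (not isolated)
Conditions: aq. HCl (1 M), THF, 0 °C to rt, under argon
Reagents that add atoms: none
Why: Both methoxymethyl enol ethers are vinylogous acetal esters with strongly acidic enol leaving groups, so dilute aqueous acid should hydrolyse them (acetal hydrolysis) at or below room temperature, well below the acidity needed to cyclise a prenyl group onto an enol oxygen.

**Compound list**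

1 | 2-iodoresorcinol (2-iodobenzene-1,3-diol) | Oc1cccc(O)c1I | starting material
2 | 2-iodo-1,3-bis(methoxymethoxy)benzene | COCOc1cccc(OCOC)c1I | intermediate
3 | 2-[4-iodo-3,5-bis(methoxymethoxy)phenyl]-4,4,5,5-tetramethyl-1,3,2-dioxaborolane | COCOc1cc(B2OC(C)(C)C(C)(C)O2)cc(OCOC)c1I | intermediate (not isolated)
4 | 4-iodo-3,5-bis(methoxymethoxy)phenol | COCOc1cc(O)cc(OCOC)c1I | intermediate
5 | prenyl bromide (1-bromo-3-methylbut-2-ene) | CC(C)=CCBr | starting material
6 | 4-iodo-3,5-bis(methoxymethoxy)-2-(3-methylbut-2-enyl)phenol | COCOc1cc(O)c(CC=C(C)C)c(OCOC)c1I | intermediate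
7 | 4-iodo-3,5-bis(methoxymethoxy)-2,6-bis(3-methylbut-2-enyl)phenol | COCOc1c(I)c(OCOC)c(CC=C(C)C)c(O)c1CC=C(C)C | intermediate
8 | 4-iodo-3,5-bis(methoxymethoxy)-2,6,6-tris(3-methylbut-2-enyl)cyclohexa-2,4-dien-1-one | COCOC1=C(I)C(OCOC)=C(CC=C(C)C)C(=O)C1(CC=C(C)C)CC=C(C)C | intermediate
9 | 2-methylpropene | CC(C)=C | starting material
10 | 9-borabicyclo[3.3.1]nonane (9-BBN) | [BH]1C2CCCC1CCC2 | starting material
11 | B-isobutyl-9-borabicyclo[3.3.1]nonane | CC(C)CB1C2CCCC1CCC2 | intermediate
12 | carbon monoxide | [C-]#[O+] | starting material
13 | 3,5-bis(methoxymethoxy)-4-(3-methylbutanoyl)-2,6,6-tris(3-methylbut-2-enyl)cyclohexa-2,4-dien-1-one | COCOC1=C(C(=O)CC(C)C)C(OCOC)=C(CC=C(C)C)C(=O)C1(CC=C(C)C)CC=C(C)C | intermediate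
14 | 5-hydroxy-3-(methoxymethoxy)-4-(3-methylbutanoyl)-2,6,6-tris(3-methylbut-2-enyl)cyclohexa-2,4-dien-1-one | COCOC1=C(CC=C(C)C)C(=O)C(CC=C(C)C)(CC=C(C)C)C(O)=C1C(=O)CC(C)C | intermediate (not isolated)
15 | lupulone (3,5-dihydroxy-4-(3-methylbutanoyl)-2,6,6-tris(3-methylbut-2-enyl)cyclohexa-2,4-dien-1-one; no stereocentre) | CC(C)=CCC1=C(O)C(C(=O)CC(C)C)=C(O)C(CC=C(C)C)(CC=C(C)C)C1=O | target

**Count and risks**

Total step count: 8. Longest linear sequence: 7 steps (steps 1, 2, 3, 4, 5, 7, 8) from 2-iodoresorcinol; step 6 is a one-step side branch.

Steps most likely to fail: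

1. Step 7. Oxidative addition at the doubly flanked iodide may be slow and end in protodeiodination, or transmetalation may precede CO insertion and give the directly alkylated product. Fallback: from 8, a Nozaki–Hiyama–Kishi coupling with 3-methylbutanal (CrCl2, 4 equiv, NiCl2, 2 mol %, DMSO–THF, rt) should give the racemic secondary alcohol 4-(1-hydroxy-3-methylbutyl)-3,5-bis(methoxymethoxy)-2,6,6-tris(3-methylbut-2-enyl)cyclohexa-2,4-dien-1-one F1. The alkenylchromium species adds to aldehydes only, so the ring ketone should be left alone. Oxidation with Dess–Martin periodinane (NaHCO3, CH2Cl2, 0 °C) then rejoins the route at 13. The acyl carbon then comes from the aldehyde instead of CO.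

2. Step 5. Once both ortho carbons carry a prenyl group, O-alkylation may overtake the quaternising C-alkylation. Fallback: from 7, O-alkylation with 3-chloro-3-methylbut-1-yne (CuCl2 cat., DBU, MeCN, 0 °C) should give the aryl 2-methylbut-3-yn-2-yl ether F2. Semi-hydrogenation (H2, Pd/CaCO3–Pb(OAc)2, quinoline, EtOAc) should give the aryl 2-methylbut-3-en-2-yl ether F3. Warming F3 in toluene (about 90 °C) should trigger an aromatic Claisen rearrangement that transfers the allyl unit with inversion, so a normal prenyl group arrives at a substituted ortho carbon. With the para carbon blocked by iodine the dienone cannot rearomatise, and the route is rejoined at 8. The O-alkylation that defeats the direct method becomes the productive pathway.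

3. Step 8. Acid-promoted cyclisation of a prenyl group onto a liberated enol oxygen (chroman formation) may compete with hydrolysis of the second acetal. Fallback: from 13, Lewis-acid-assisted thiolysis without protic acid or water (ZnBr2, n-PrSH, CH2Cl2, 0 °C) should transfer both methoxymethyl groups to sulfur and, after neutral aqueous work-up, return the route at 15. It passes through 14 and forms no compound outside the list (F0).

**Further compounds**

F1 | step 7 | 4-(1-hydroxy-3-methylbutyl)-3,5-bis(methoxymethoxy)-2,6,6-tris(3-methylbut-2-enyl)cyclohexa-2,4-dien-1-one (racemic) | COCOC1=C(C(O)CC(C)C)C(OCOC)=C(CC=C(C)C)C(=O)C1(CC=C(C)C)CC=C(C)C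
F2 | step 5 | 4-iodo-3,5-bis(methoxymethoxy)-2,6-bis(3-methylbut-2-enyl)phenyl 2-methylbut-3-yn-2-yl ether | C#CC(C)(C)Oc1c(CC=C(C)C)c(OCOC)c(I)c(OCOC)c1CC=C(C)C
F3 | step 5 | 4-iodo-3,5-bis(methoxymethoxy)-2,6-bis(3-methylbut-2-enyl)phenyl 2-methylbut-3-en-2-yl ether | C=CC(C)(C)Oc1c(CC=C(C)C)c(OCOC)c(I)c(OCOC)c1CC=C(C)C
F0 | step 8 | none | none
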